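## Analysis of the target

CNP0230210.1 is a cis-fused tetrahydrofuro[3,2-b]pyran-5-one with a six-carbon side chain. Numbered from the lactone carbonyl (C1) to the terminal methyl (C12), the δ-lactone holds C1–C5 and O5, and the tetrahydrofuran holds C4–C7 and O4. There are seven stereocentres: five contiguous ones in the core (3R,4R,5R,6R,7S) and two in the chain (10S,11R), an anti-diol carried as C10 benzoate and C11 acetate behind an E-C8=C9 double bond. On the tetrahydrofuran the two lactone bonds, the C6 hydroxyl and the C7 alkenyl group all lie on one face, so the chain sits on the concave side of the bicycle; on the lactone ring O3, O4 and C6 are likewise mutually cis. The sensitive groups are the β-hydroxy lactone (elimination to the 2,3-unsaturated lactone), the alkene flanked by an allylic ether and an allylic benzoate (both ionisable), and two different esters on neighbouring oxygens (acyl migration as soon as one is free). The difficulties are the contra-thermodynamic centre C7, the four neighbouring oxygens O3–O6 that each need a different role, and the late placement of the esters. The strategy rests on C1–C6 being a 2-deoxy-D-lyxo-hexono-1,5-lactone. Its carbinol carbons C3, C4 and C5 have the configuration of the cis,trans-triol of quinic acid, and C2 and C6 are the two ring methylenes. C1 and C6 are therefore neighbours in a quinic-derived cyclohexanone, and the hexonate follows by inserting one oxygen atom between them.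

## Retrosynthetic reasoning

**C8=C9.** The target 22 is cut at its only C=C bond into the vinyl tetrahydrofuran lactone 14 and the terminal alkene 21. Here the seven stereocentres fall into two sets that do not influence each other, and both halves can carry their final oxygen pattern, so no ester has to be placed after the union. The forward cross-metathesis must join two hindered, allylically oxygenated vinyl groups with E geometry in the presence of two free hydroxyls.

**Side chain.** Alkene 21 goes back through hydroxy benzoate 20, silyl ether 19 and allylic alcohol 18 to aldehyde 17 and methyl (R)-lactate 15. The C9–C10 bond is cut because C11 then comes from the chiral pool and C10 from a non-chelation addition of a vinyl nucleophile (anti). The benzoate is placed before the acetate so that no hydroxyl is freed next to an ester under basic conditions.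

**O4–C7.** In 14 the ether bond O4–C7 is cut, leading to the cis-vinyl epoxide 12, in which O3 and O4 are still tied in the acetal. C7 lies on the concave face and cannot be set by equilibration; an invertive opening of an allylic epoxide carbon sets it stereospecifically. With the acetal oxygen O4 as nucleophile, O3 is never a free hydroxyl while the electrophile is present.

**C6–C7.** Epoxide 12 comes from the syn-chlorohydrin 11, and 11 from aldehyde 9 by chloroallylation. One C–C bond and both new stereocentres are made in one reagent-controlled step; the chloride is the leaving group that turns the adduct into the epoxide.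

**Lactone transposition.** Aldehyde 9 comes from alcohol 8, and 8 from the seven-membered lactone 6 by removing the silyl group on O5. The acyl group then moves from O6 to O5, which puts the lactone where the target has it and frees C6 for oxidation.

**Key disconnection.** Lactone 6 is cut at C6–O and O–C1, that is, one oxygen is taken out of the ring, giving cyclohexanone 5. This is the step that converts a carbocycle from the chiral pool into the open 2-deoxyhexonate with C1 to C6 in the right order. The forward reaction must insert oxygen on the C6 side of the carbonyl and not on the C2 side.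

**Ketone.** Ketone 5 follows from hydroxy ketone 4, triol 3 and acetonide lactone 2, all known degradation products of D-(−)-quinic acid 1. The carboxyl carbon is lost, and C3, C4 and C5 are never touched.

## Alternatives that were turned down

**Alternative 1:** The disconnection is the C1–C2 bond together with the lactone C1–O5 bond, C1 arriving last as CO. In the forward key step the terminal C2–C3 epoxide A1 is carbonylated with [(salph)Al(THF)2][Co(CO)4] under CO; A1 already carries the tetrahydrofuran, the side chain and a free C5 hydroxyl. The cobaltate opens the epoxide at C2, CO inserts, and O5 takes up the acyl group to give A2, the C6 silyl ether of the target.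
- For it: C3 keeps the epoxide oxygen, so its configuration is never at risk. A hexose precursor supplies four contiguous oxygenated centres, one more than quinic acid. The β-hydroxy lactone is made in a single step, with no migration question.
- Against it: the step is run on the complete molecule. The normal fate of the acyl cobalt species is capture by the aluminium-bound C3 alkoxide to give a β-lactone; acylation of the neutral secondary O5 must outrun that, or a second acyl shift is needed. The Lewis-acidic aluminium cation and the nucleophilic cobaltate meet an allylic benzoate and an allylic ether, which can ionise. A failure costs the whole sequence.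
- Comparison: it is stronger in chiral-pool coverage and in brevity of the end game. The chosen route instead puts its one uncertain step at step 5, on material made in four operations from a cheap acid, and uses only a peracid.

**Alternative 2:** The disconnection is the O4–C7 bond with transposition of the double bond. In the forward key step zerovalent palladium (Pd2(dba)3, PPh3) ionises the allylic C9–O bond of the vinyl epoxide A3, and the C4 hydroxyl attacks C7 of the π-allyl unit, giving A4 with the E-alkene and a free C10 hydroxyl.
- For it: ring closure, alkene geometry and the distinction between O10 (free) and O11 (acetate) come from one step. The whole chain is already attached, so no late coupling of two hindered olefins is needed. Double inversion carries the C9 configuration to C7.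
- Against it: the C10 alkoxide is released next to the C11 acetate, and a 1,2-acyl shift under these basic conditions would scramble the two ester positions before the benzoate is introduced. The allylic ether in A4 can be re-ionised by the same catalyst, which opens a path to the more stable epimer with the chain on the convex face. A3 needs three contiguous centres at C9–C11, the C6 centre, an E-alkene and a free O4–H beside a protected O3, all before the key step. The 2-deoxy lactone still has to be made separately.
- Comparison: it is the more convergent plan at the ring-closure stage. The chosen route closes the ring by an invertive epoxide opening that fixes C7 kinetically, and it draws C3–C5 and the lactone from one starting material.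

**Alternative 3:** The disconnection is the C2=C3 bond of an unsaturated lactone and the terminal methylene on C8, both traced to the strained alkene of the oxanorbornene acrylate A5. In the forward key step the second-generation Grubbs catalyst under ethylene opens the C3=C8 bond and the acrylate on O5 closes onto C3, giving the vinyl tetrahydrofuran A6.
- For it: it is by far the shortest way to the bicycle. All four tetrahydrofuran centres (C4–C7) come from a meso precursor with one desymmetrisation, ring strain drives the step, and the vinyl group for the side chain appears automatically.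
- Against it: the target needs the two oxygens O5 and O6 cis to the carbons that were the alkene bridge, so A5 must be the endo-diol. Dihydroxylation of an oxanorbornadiene gives the exo-diol; the endo-diol has to come from a reversible cycloaddition with little endo preference. A6 also has no oxygen on C3. It must be added across C2=C3 cis to O4, that is, from the concave face of the cis-fused bicycle, against the steric bias and in a reversible conjugate addition.
- Comparison: it is stronger on step count for C4–C7, and its last step would be the same cross-metathesis as here. The chosen route has the C3 hydroxyl in the right configuration from the start and makes C6 and C7 under reagent control.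

Key step: step 5

## Route

Assumption: locants C1–C12 follow the chain from the lactone carbonyl to the terminal methyl, each oxygen takes the locant of its carbon, and the quinic acid ring carbons keep these locants (C1 is the carbinol carbon that becomes the ketone).

Step 1
Reactants: 1 D-(−)-quinic acid
Product: 2 3,4-O-isopropylidenequinic acid 1,5-lactone
Conditions: 2,2-dimethoxypropane, TsOH·H2O (cat.), acetone, reflux
Reagents that add atoms: 2,2-dimethoxypropane, COC(C)(C)OC
Why: Acid-catalysed acetalisation takes the only cis-diol (O3/O4) and the carboxyl lactonises onto O5, which is cis to it; this is the standard one-pot protection of quinic acid.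

Step 2
Reactants: 2 3,4-O-isopropylidenequinic acid 1,5-lactone
Product: 3 1-(hydroxymethyl)-3,4-O-isopropylidenecyclohexane-1,3,4,5-tetrol (reduced lactone, configuration of quinic acid)
Conditions: NaBH4, EtOH, 0 °C to rt
Reagents that add atoms: none
Why: Borohydride reduction of the strained bicyclic lactone gives the primary alcohol and releases O5–H; the acetal is inert.

Step 3
Reactants: 3 1-(hydroxymethyl)-3,4-O-isopropylidenecyclohexane-1,3,4,5-tetrol
Product: 4 (3R,4S,5R)-5-hydroxy-3,4-(isopropylidenedioxy)cyclohexanone
Conditions: NaIO4, H2O (phosphate buffer, pH 6–7), 0 °C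
Reagents that add atoms: none
Why: Periodate glycol cleavage of the only free vicinal diol (C1–OH/CH2OH) removes the former carboxyl carbon as formaldehyde and turns C1 into the ketone.

Step 4
Reactants: 4 (3R,4S,5R)-5-hydroxy-3,4-(isopropylidenedioxy)cyclohexanone
Product: 5 (3R,4R,5R)-5-(tert-butyldimethylsilyloxy)-3,4-(isopropylidenedioxy)cyclohexanone
Conditions: TBSCl, imidazole, DMAP (cat.), DMF, 0 °C to rt
Reagents that add atoms: tert-butyldimethylsilyl chloride, CC(C)(C)[Si](C)(C)Cl
Why: Silylation of the secondary alcohol under weakly basic conditions avoids β-elimination of the β-hydroxy ketone; the silyl ether makes O5 the most electron-rich and the bulkiest of the three ring oxygens.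

Step 5
Reactants: 5 (3R,4R,5R)-5-(tert-butyldimethylsilyloxy)-3,4-(isopropylidenedioxy)cyclohexanone
Product: 6 (4R,5R,6R)-6-(tert-butyldimethylsilyloxy)-4,5-(isopropylidenedioxy)oxepan-2-one
Conditions: mCPBA, NaHCO3, CH2Cl2, 0 °C to rt
Reagents that add atoms: m-chloroperoxybenzoic acid, OOC(=O)c1cccc(Cl)c1
Why: The peracid adds to the ketone to give the tetrahedral peroxy hemiketal (Criegee intermediate), and an α-carbon then shifts from C1 to the proximal peroxide oxygen while m-chlorobenzoate leaves. The closest known reaction type is the peracid Baeyer–Villiger ring expansion of polyoxygenated cyclohexanones to ε-lactones. The seven-membered ring arises by insertion of one oxygen into the existing six-membered ring (a 1,2-shift, not an end-to-end cyclisation), which forms the C6–O and O–C1 bonds. No stereocentre is made; the migrating C6 is a methylene group and C3, C4 and C5 are spectators. The selectivity the step needs is migration of C6 in preference to C2, both being primary. C2 is attached to C3, whose oxygen belongs to the acetal and is the poorer donor, whereas C6 is attached to C5 with the more electron-rich silyl ether. In the chair with the silyloxy group axial, as is common for β-silyloxy cyclohexanones, the C5–O5 bond is gauche to C1–C6, while the equatorial C3–O3 bond is antiperiplanar to C1–C2 and withdraws electron density from it. These are biases and not guarantees; the regioisomeric lactones are separable and their proportion has to be determined.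

Step 6
Reactants: 6 (4R,5R,6R)-6-(tert-butyldimethylsilyloxy)-4,5-(isopropylidenedioxy)oxepan-2-one
Product: 8 2-deoxy-3,4-O-isopropylidene-D-lyxo-hexono-1,5-lactone, via hydroxy ε-lactone 7 (not isolated)
Conditions: Bu4NF, AcOH (1:1), THF, 0 °C to rt
Reagents that add atoms: none
Why: Fluoride cleaves the Si–O bond; the freed O5–H transacylates through a six-membered tetrahedral intermediate (6-exo-trig) to the less strained δ-lactone and releases the primary C6–OH. O4 stays locked in the acetal, so no γ-lactone can form.

Step 7
Reactants: 8 2-deoxy-3,4-O-isopropylidene-D-lyxo-hexono-1,5-lactone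
Product: 9 2-deoxy-3,4-O-isopropylidene-D-lyxo-hexodialdono-1,5-lactone (C6 aldehyde of 8)
Conditions: Dess–Martin periodinane, NaHCO3, CH2Cl2, 0 °C to rt
Reagents that add atoms: none
Why: Neutral periodinane oxidation of the primary alcohol; no base is present that could epimerise C5 or eliminate O4, and the aldehyde is used crude.

Step 8
Reactants: 9 2-deoxy-3,4-O-isopropylidene-D-lyxo-hexodialdono-1,5-lactone
Product: 11 (6S,7S)-7-chloro-2,7,8,9-tetradeoxy-3,4-O-isopropylidene-non-8-enono-1,5-lactone (syn-chlorohydrin; C3–C5 as in 8), via O6-borinate 10 (not isolated)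
Conditions: allyl chloride, LiN(c-C6H11)2, (+)-Ipc2BOMe, BF3·OEt2, Et2O/THF, −95 °C; then 9, −95 °C; then pH 7 buffer, H2O2, MeOH, 0 °C
Reagents that add atoms: allyl chloride, C=CCCl
Why: (Z)-γ-Chloroallylboration through a chair six-membered transition state gives the syn-chlorohydrin. The isopinocampheyl groups derived from (−)-α-pinene direct the allyl unit to the Re face of the aldehyde, which is also the Felkin–Anh face (new O6 anti to O5), so reagent and substrate control reinforce each other. Allylboranes leave lactones untouched.

Step 9
Reactants: 11 (6S,7S)-syn-chlorohydrin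
Product: 12 (6R,7R)-6,7-anhydro-2,8,9-trideoxy-3,4-O-isopropylidene-non-8-enono-1,5-lactone (cis-vinyl epoxide; C3–C5 as in 8)
Conditions: DBU, CH2Cl2, 0 °C
Reagents that add atoms: none
Why: Intramolecular Williamson closure (3-exo-tet) with inversion at C7 converts the syn-chlorohydrin into the cis-epoxide. The acetal keeps O4 from displacing the chloride directly, and the amidine is too weak a base to enolise the lactone at this temperature.

Step 10
Reactants: 12 (6R,7R)-cis-vinyl epoxide
Product: 14 (3R,4R,5R,6R,7S)-4,7-anhydro-2,8,9-trideoxy-non-8-enono-1,5-lactone (vinyl tetrahydrofuran diol), via O3-hemiketal 13 (not isolated)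
Conditions: BF3·OEt2 (1.1 equiv), CH2Cl2, −78 to −30 °C; then aq. NaHCO3
Reagents that add atoms: none
Why: The Lewis acid activates the vinyl epoxide, and the acetal oxygen O4 opens it at the allylic carbon C7 (5-endo, inversion), which closes the tetrahydrofuran with the vinyl group cis to O6; the oxonium ion then sheds the isopropylidene group, which leaves as acetone on aqueous work-up. O3 cannot compete because its attack would give a bridged oxonium ion. Endo opening of vinyl epoxides at the allylic carbon and participation of ether or acetal oxygens in epoxide opening are both known reaction types.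

Step 11
Reactants: 15 methyl (R)-lactate
Product: 16 methyl (R)-2-(tert-butyldimethylsilyloxy)propanoate
Conditions: TBSCl, imidazole, DMF, rt
Reagents that add atoms: tert-butyldimethylsilyl chloride, CC(C)(C)[Si](C)(C)Cl
Why: Standard silylation; a silyl ether is non-chelating and steers the later addition to the Felkin–Anh product.

Step 12
Reactants: 16 methyl (R)-2-(tert-butyldimethylsilyloxy)propanoate
Product: 17 (R)-2-(tert-butyldimethylsilyloxy)propanal
Conditions: i-Bu2AlH, CH2Cl2, −78 °C; aq. Rochelle salt
Reagents that add atoms: none
Why: Partial reduction of the ester; the tetrahedral aluminium hemiacetal is stable at −78 °C and gives the aldehyde on work-up without loss of configuration at the α-carbon.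

Step 13
Reactants: 17 (R)-2-(tert-butyldimethylsilyloxy)propanal
Product: 18 (3S,4R)-4-(tert-butyldimethylsilyloxy)pent-1-en-3-ol
Conditions: CH2=CHMgBr, THF, −78 °C; aq. NH4Cl
Reagents that add atoms: vinylmagnesium bromide, C=C[Mg]Br
Why: Non-chelation (Felkin–Anh) addition to the α-silyloxy aldehyde gives the 3,4-anti alcohol as the main product; the minor syn epimer is removed by chromatography.

Step 14
Reactants: 18 (3S,4R)-4-(tert-butyldimethylsilyloxy)pent-1-en-3-ol
Product: 19 (3S,4R)-4-(tert-butyldimethylsilyloxy)pent-1-en-3-yl benzoate
Conditions: BzCl, pyridine, DMAP (cat.), CH2Cl2, 0 °C to rt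
Reagents that add atoms: benzoyl chloride, O=C(Cl)c1ccccc1
Why: Acylation of the only free hydroxyl puts the benzoate on O10 while O11 is still silylated.

Step 15
Reactants: 19 (3S,4R)-4-(tert-butyldimethylsilyloxy)pent-1-en-3-yl benzoate
Product: 20 (3S,4R)-4-hydroxypent-1-en-3-yl benzoate
Conditions: HF·pyridine, THF, 0 °C to rt
Reagents that add atoms: none
Why: Desilylation in an acidic fluoride medium, in which the 1,2-shift of the benzoate to the new hydroxyl is slow.

Step 16
Reactants: 20 (3S,4R)-4-hydroxypent-1-en-3-yl benzoate
Product: 21 (3S,4R)-4-acetoxypent-1-en-3-yl benzoate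
Conditions: Ac2O, pyridine, DMAP (cat.), CH2Cl2, 0 °C
Reagents that add atoms: acetic anhydride, CC(=O)OC(C)=O
Why: Fast catalysed acetylation traps O11 before any acyl migration can occur.

Step 17
Reactants: 14 (3R,4R,5R,6R,7S)-vinyl tetrahydrofuran diol, 21 (3S,4R)-4-acetoxypent-1-en-3-yl benzoate
Product: 22 CNP0230210.1, (3R,4R,5R,6R,7S,8E,10S,11R)-11-acetoxy-4,7-anhydro-10-benzoyloxy-2,8,9,12-tetradeoxy-dodec-8-enono-1,5-lactone
Conditions: second-generation Hoveyda–Grubbs catalyst RuCl2(H2IMes)(=CH-C6H4-2-O-i-Pr) (10 mol %), 21 (3 equiv), CH2Cl2, 40 °C
Reagents that add atoms: none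
Why: Olefin cross-metathesis of two monosubstituted alkenes with loss of ethylene; the bulky allylic substituents on both sides favour the E-alkene, and ruthenium alkylidenes tolerate free hydroxyls, esters and the lactone.

## Compound list

1 | D-(−)-quinic acid | OC(=O)[C@]1(O)C[C@@H](O)[C@@H](O)[C@H](O)C1 | starting material
2 | 3,4-O-isopropylidenequinic acid 1,5-lactone | O=C1O[C@@H]2C[C@@]1(O)C[C@H]3OC(C)(C)O[C@@H]23 | intermediate
3 | 1-(hydroxymethyl)-3,4-O-isopropylidenecyclohexane-1,3,4,5-tetrol | OC[C@]1(O)C[C@H]2OC(C)(C)O[C@H]2[C@H](O)C1 | intermediate
4 | (3R,4S,5R)-5-hydroxy-3,4-(isopropylidenedioxy)cyclohexanone | O=C1C[C@H]2OC(C)(C)O[C@H]2[C@H](O)C1 | intermediate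
5 | (3R,4R,5R)-5-(tert-butyldimethylsilyloxy)-3,4-(isopropylidenedioxy)cyclohexanone | O=C1C[C@H]2OC(C)(C)O[C@H]2[C@H](O[Si](C)(C)C(C)(C)C)C1 | intermediate
6 | (4R,5R,6R)-6-(tert-butyldimethylsilyloxy)-4,5-(isopropylidenedioxy)oxepan-2-one | O=C1C[C@H]2OC(C)(C)O[C@H]2[C@H](O[Si](C)(C)C(C)(C)C)CO1 | intermediate
7 | 6-hydroxy-4,5-(isopropylidenedioxy)oxepan-2-one (desilylated 6) | O=C1C[C@H]2OC(C)(C)O[C@H]2[C@H](O)CO1 | intermediate (not isolated)
8 | 2-deoxy-3,4-O-isopropylidene-D-lyxo-hexono-1,5-lactone | O=C1C[C@H]2OC(C)(C)O[C@H]2[C@@H](CO)O1 | intermediate
9 | 2-deoxy-3,4-O-isopropylidene-D-lyxo-hexodialdono-1,5-lactone | O=C1C[C@H]2OC(C)(C)O[C@H]2[C@@H](C=O)O1 | intermediate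
10 | O6-bis(isopinocampheyl)borinate of 11 | O=C1C[C@H]2OC(C)(C)O[C@H]2[C@@H]([C@H](OB([C@H]3C[C@H]4C[C@@H]([C@@H]3C)C4(C)C)[C@H]3C[C@H]4C[C@@H]([C@@H]3C)C4(C)C)[C@@H](Cl)C=C)O1 | intermediate (not isolated)
11 | (6S,7S)-7-chloro-2,7,8,9-tetradeoxy-3,4-O-isopropylidene-non-8-enono-1,5-lactone | O=C1C[C@H]2OC(C)(C)O[C@H]2[C@@H]([C@H](O)[C@@H](Cl)C=C)O1 | intermediate
12 | (6R,7R)-6,7-anhydro-2,8,9-trideoxy-3,4-O-isopropylidene-non-8-enono-1,5-lactone | O=C1C[C@H]2OC(C)(C)O[C@H]2[C@@H]([C@@H]3O[C@@H]3C=C)O1 | intermediate
13 | O3-(2-hydroxyprop-2-yl) hemiketal of 14 | C=C[C@@H]1O[C@H]2[C@H](OC(=O)C[C@H]2OC(C)(C)O)[C@@H]1O | intermediate (not isolated)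
14 | (3R,4R,5R,6R,7S)-4,7-anhydro-2,8,9-trideoxy-non-8-enono-1,5-lactone | C=C[C@@H]1O[C@H]2[C@H](OC(=O)C[C@H]2O)[C@@H]1O | intermediate
15 | methyl (R)-lactate | C[C@@H](O)C(=O)OC | starting material
16 | methyl (R)-2-(tert-butyldimethylsilyloxy)propanoate | CC(C)(C)[Si](C)(C)O[C@H](C)C(=O)OC | intermediate
17 | (R)-2-(tert-butyldimethylsilyloxy)propanal | CC(C)(C)[Si](C)(C)O[C@H](C)C=O | intermediate
18 | (3S,4R)-4-(tert-butyldimethylsilyloxy)pent-1-en-3-ol | CC(C)(C)[Si](C)(C)O[C@H](C)[C@H](C=C)O | intermediate
19 | (3S,4R)-4-(tert-butyldimethylsilyloxy)pent-1-en-3-yl benzoate | CC(C)(C)[Si](C)(C)O[C@H](C)[C@H](C=C)OC(=O)c1ccccc1 | intermediate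
20 | (3S,4R)-4-hydroxypent-1-en-3-yl benzoate | O[C@H](C)[C@H](C=C)OC(=O)c1ccccc1 | intermediate
21 | (3S,4R)-4-acetoxypent-1-en-3-yl benzoate | CC(=O)O[C@H](C)[C@H](C=C)OC(=O)c1ccccc1 | intermediate
22 | CNP0230210.1 | CC(=O)O[C@H](C)[C@H](/C=C/[C@@H]1O[C@H]2[C@H](OC(=O)C[C@H]2O)[C@@H]1O)OC(=O)c1ccccc1 | target

## Step count and risk

Total step count: 17. Longest linear sequence: 11 steps (steps 1–10 and 17); the side chain takes 6 steps (11–16).

**Step 5 (key step).** The most likely failure is migration of the wrong methylene (C2) or unselective migration, because the two α-carbons differ only through oxygen substituents one bond further out. The fallback sets out from 4 and comes back at 8. It makes C6 an α-oxygenated secondary carbon, whose preference to migrate is established.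
- The hydroxy ketone 4 is dehydrated (MsCl, Et3N) to the 3,4-O-isopropylidene cyclohexenone F1.
- OsO4 with N-methylmorpholine N-oxide adds two hydroxyls to the face opposite the acetal, which restores O5 trans to O4 and gives the dihydroxy ketone F2.
- 2,2-Dimethoxypropane with PPTS gives the di-O-isopropylidene ketone F3.
- mCPBA then gives the acyloxy acetal lactone F4 with no regiochemical question.
- K2CO3 and NaBH4 in MeOH at 0 °C open F4, release acetone from O5/O6 and reduce the C6 aldehyde as it forms, giving the dihydroxy ester F5.
- F5 lactonises onto O5 with PPTS in toluene to 8.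

**Step 10.** The most likely failures are loss of stereospecificity through an allyl cation, Lewis-acid rearrangement of the vinyl epoxide to a carbonyl compound, or participation of the lactone carbonyl in place of O4. The fallback sets out from 9 and comes back at 14; it replaces the epoxide by an alkene activated as a seleniranium ion.
- CrCl2/NiCl2-mediated (Nozaki–Hiyama–Kishi) addition of (E)-1-iodopropene to 9 gives the (E)-allylic alcohol F6, with Felkin–Anh control at C6 and separation of the minor epimer.
- N-(Phenylseleno)phthalimide with catalytic camphorsulfonic acid in CH2Cl2 lets the acetal oxygen O4 close onto C7 (5-exo), the allylic hydroxyl directing the new C–O bond cis to itself; after loss of acetone this gives the phenylselenide F7.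
- H2O2 oxidation and syn-elimination of the selenoxide away from the oxygen-bearing C7 give the vinyl group of 14.

**Step 8.** The most likely failures are decomposition or C5 epimerisation of the α-acyloxy aldehyde and attack on the lactone while the borane is generated under strongly basic conditions, or erosion of facial selectivity. The fallback sets out from 6 and comes back at 14; it runs the same chemistry on an open-chain α-silyloxy aldehyde and closes the lactone last.
- NaOMe (cat.) in MeOH at −20 °C, with short contact to avoid silyl migration, opens 6 to the hydroxy ester F8.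
- Dess–Martin oxidation gives the α-silyloxy aldehyde F9.
- The chloroallylborane of step 8 gives the chlorohydrin F10.
- DBU gives the cis-epoxide F11.
- BF3·OEt2 gives the tetrahydrofuran ester F12.
- HF·pyridine, then PPTS in toluene at 50 °C, desilylates and lactonises to 14.

**Step 17.** The most likely failures are slow or unproductive metathesis, because the vinyl group sits on the concave face and both partners are hindered allylic-oxygenated olefins, and double-bond migration by ruthenium hydrides. The fallback sets out from 11 and 21 and comes back at 22; it moves the metathesis ahead of the ring closure, where the vinyl group is not yet buried.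
- Cross-metathesis of 11 with 21 gives the full-chain chlorohydrin F13.
- DBU gives the full-chain cis-epoxide F14.
- BF3·OEt2, as in step 10, closes the tetrahydrofuran and gives 22 directly.
- The price is a more cation-stabilising allylic position and a neighbouring benzoate during ring closure, which is why this order is not the first choice.

## Further compounds

F1 | step 5 | 3,4-O-isopropylidene cyclohex-5-enone (from 4) | O=C1C[C@H]2OC(C)(C)O[C@H]2C=C1
F2 | step 5 | 5,6-dihydroxy-3,4-(isopropylidenedioxy)cyclohexanone, new hydroxyls trans to O4 | O=C1C[C@H]2OC(C)(C)O[C@H]2[C@H](O)[C@@H]1O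
F3 | step 5 | 3,4:5,6-di-O-isopropylidene ketone | O=C1C[C@H]2OC(C)(C)O[C@H]2[C@@H]3OC(C)(C)O[C@H]13
F4 | step 5 | acyloxy acetal ε-lactone (oxygen between C1 and C6) | O=C1C[C@H]2OC(C)(C)O[C@H]2[C@@H]3OC(C)(C)O[C@@H]3O1
F5 | step 5 | methyl 2-deoxy-3,4-O-isopropylidene-D-lyxo-hexonate | COC(=O)C[C@H]1OC(C)(C)O[C@H]1[C@H](O)CO
F6 | step 10 | (6R,7E)-2,7,8,9-tetradeoxy-3,4-O-isopropylidene-non-7-enono-1,5-lactone | O=C1C[C@H]2OC(C)(C)O[C@H]2[C@@H]([C@H](O)/C=C/C)O1
F7 | step 10 | (8S)-4,7-anhydro-2,8,9-trideoxy-8-(phenylseleno)nonono-1,5-lactone | C[C@H]([Se]c1ccccc1)[C@@H]1O[C@H]2[C@H](OC(=O)C[C@H]2O)[C@@H]1O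
F8 | step 8 | methyl 5-O-(tert-butyldimethylsilyl)-2-deoxy-3,4-O-isopropylidene-D-lyxo-hexonate | COC(=O)C[C@H]1OC(C)(C)O[C@H]1[C@H](O[Si](C)(C)C(C)(C)C)CO
F9 | step 8 | C6 aldehyde of F8 | COC(=O)C[C@H]1OC(C)(C)O[C@H]1[C@H](O[Si](C)(C)C(C)(C)C)C=O
F10 | step 8 | open-chain syn-chlorohydrin methyl ester | COC(=O)C[C@H]1OC(C)(C)O[C@H]1[C@H](O[Si](C)(C)C(C)(C)C)[C@H](O)[C@@H](Cl)C=C
F11 | step 8 | open-chain cis-vinyl epoxide methyl ester | COC(=O)C[C@H]1OC(C)(C)O[C@H]1[C@H](O[Si](C)(C)C(C)(C)C)[C@@H]2O[C@@H]2C=C
F12 | step 8 | methyl 4,7-anhydro-5-O-(tert-butyldimethylsilyl)-2,8,9-trideoxy-non-8-enonate | COC(=O)C[C@@H](O)[C@H]1O[C@@H](C=C)[C@@H](O)[C@H]1O[Si](C)(C)C(C)(C)C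
F13 | step 17 | full-chain syn-chlorohydrin (11 joined to 21 at C8=C9) | O=C1C[C@H]2OC(C)(C)O[C@H]2[C@@H]([C@H](O)[C@@H](Cl)/C=C/[C@H](OC(=O)c3ccccc3)[C@@H](C)OC(C)=O)O1
F14 | step 17 | full-chain cis-epoxide | O=C1C[C@H]2OC(C)(C)O[C@H]2[C@@H]([C@@H]3O[C@@H]3/C=C/[C@H](OC(=O)c4ccccc4)[C@@H](C)OC(C)=O)O1
A1 | alternative 1 | C2–C3 epoxide with free C5 hydroxyl and C6 silyl ether | CC(=O)O[C@H](C)[C@H](/C=C/[C@@H]1O[C@H]([C@H]2CO2)[C@H](O)[C@@H]1O[Si](C)(C)C(C)(C)C)OC(=O)c1ccccc1
A2 | alternative 1 | target as its C6 tert-butyldimethylsilyl ether | CC(=O)O[C@H](C)[C@H](/C=C/[C@@H]1O[C@H]2[C@H](OC(=O)C[C@H]2O)[C@@H]1O[Si](C)(C)C(C)(C)C)OC(=O)c1ccccc1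
A3 | alternative 2 | (7E)-9,10-epoxide with free C4 hydroxyl, C9 configured for double inversion | CC(=O)O[C@H](C)[C@H]1O[C@@H]1/C=C/[C@@H](O[Si](C)(C)C(C)(C)C)[C@H]1OC(=O)C[C@@H](O[Si](C)(C)C(C)(C)C)[C@H]1O
A4 | alternative 2 | bicyclic core with E-alkene, free C10 hydroxyl, C11 acetate, O3 and O6 silyl ethers | CC(=O)O[C@H](C)[C@H](/C=C/[C@@H]1O[C@H]2[C@H](OC(=O)C[C@H]2O[Si](C)(C)C(C)(C)C)[C@@H]1O[Si](C)(C)C(C)(C)C)O
A5 | alternative 3 | endo-cis-diol 7-oxanorbornene, O5 acrylate, O6 silyl ether | C=CC(=O)O[C@@H]1[C@H](O[Si](C)(C)C(C)(C)C)[C@@H]2C=C[C@H]1O2
A6 | alternative 3 | C7-vinyl tetrahydrofuran fused to the 2,3-unsaturated δ-lactone | C=C[C@@H]1O[C@H]2[C@H](OC(=O)C=C2)[C@@H]1O[Si](C)(C)C(C)(C)C
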